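A small charge of protic impurity, half the electrophile's, stands in every flask here, and the electrophile that goes missing without becoming target can be timed on its own clock.

| setting | cedar | larch | teal | grey |
|---|---|---|---|---|
| electrophile | 0.40 M | 0.40 M | 0.40 M | 0.40 M |
| nucleophile | 0.70 equiv | 1.3 equiv | 1.80 equiv | 0.900 equiv |
| protic impurity | 0.20 M | 0.20 M | 0.200 M | 0.200 M |
| remark | run made earlier | run made earlier |  |  |
| time |  |  | 2.5 h | 2.5 h |

| run | time / min | electrophile / % | target / % |
|---|---|---|---|
| cedar | 25.0 | 81.8 | 13.5 |
| cedar | 50.0 | 71.7 | 19.0 |
| cedar | 80.0 | 65.1 | 22.8 |
| cedar | 120 | 58.8 | 25.1 |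
| larch | 8.00 | 87.9 | 9.9 |
| larch | 20.0 | 76.9 | 19.7 |
| larch | 50.0 | 62.5 | 30.2 |
| larch | 120 | 47.5 | 38.2 |

(standard deviation of a reading: 0.3 percentage points)

1. part of the electrophile that has reacted at the end, teal
2. part of the electrophile that has reacted at the end, grey
3. what raising the equivalents of nucleophile from its lowest to its highest value here does to the part of the electrophile that has reacted (changes below 5 percentage points count as none) (it falls / no change / it rises)

- the analysis behind the earlier runs scatters by 0.3 percentage points, standard deviation

Read three clocks off larch, fastest first. Target made per share of electrophile present runs at 0.0132 min⁻¹ in the first interval and at 0.00208 min⁻¹ in the last, so the power to make target fades with a lifetime of 43.9 min. The second clock, target making at its opening pace, has a lifetime of 75.8 min. Because the fading is faster, target stalls with electrophile still standing.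

The slowest clock is the missing share, electrophile lost and not found as target. Between the last two larch readings it grows by 7 percentage points in 70.0 min, while electrophile averages 55.0%. That gives the side lifetime, the time the electrophile would take to go by this route at a pseudo-first-order pace, 9.17 h. Side share is then mean electrophile share times time over side lifetime.

The asked 2.5 h is 3.42 fading lifetimes but 0.273 side lifetimes, so both flasks end past the stall and early on the slow clock. For grey, with cedar's 65.1% at 80.0 min standing in for the mean, I reckon a side share of 17.8%.

The forecast gives 63% for teal and 49% for grey, and on the trend, it rises. It reads the stall its own way, “The nucleophile is dying, with a lifetime of about 50 min.”, against my 43.9 min.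

The flask gives 62.4% for teal and 49.1% for grey: it rises, by 13 points.

    electrophile + nucleophile → acid set free + target (k = 1.90 M⁻¹ h⁻¹)
    nucleophile + acid set free ⇌ protonated nucleophile, settled at all times (K = 831 M⁻¹)
    2 nucleophile → homo dimer (k = 1.50 M⁻¹ h⁻¹)
    acid set free → by-product carried off (k = 2.23 h⁻¹)
    electrophile + protic impurity → quenched substrate (k = 0.657 M⁻¹ h⁻¹)

Grey ends with 17.5% as quenched substrate, against the 17.8% reckoned. Grey's answer moves by 5 points at 0.669 equiv or 1.18 equiv of nucleophile, or at 1.85 h or 3.34 h, and a forecast this close could fail there. In teal, electrophile falls from 48.9% at 1.25 h to 37.6% at 2.50 h, a late stretch whose midpoint, 43.2%, can stand for the mean share. Over that stretch the side lifetime gives 5.9 points, and teal's quenched substrate grows by 5.3 points.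

The numbers in the tables were generated by integration on assumed constants.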